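The numbers in the tables are simulated for substances that don't exist, noise included.

Friday's charge cannot explain Friday's run: J stood at 12% by 0.417 min, with 88% of Z present and 0.95 equiv of X charged. X was never read, so I followed the X charged.

| flask | Z | X | temperature | remark | time |
|---|---|---|---|---|---|
| Thursday's | 0.044 M | 0.47 equiv | 56 °C | run made earlier |  |
| Saturday's | 0.044 M | 0.71 equiv | 81 °C | run made earlier |  |
| Friday's | 0.088 M | 0.95 equiv | 56 °C | run made earlier |  |
| green | 0.044 M | 0.950 equiv | 45 °C |  | 10 min |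
| amber | 0.044 M | 0.950 equiv | 90 °C |  | 10 min |
| red | 0.044 M | 0.950 equiv | 60 °C |  | 10 min |
| blue | 0.044 M | 0.950 equiv | 75 °C |  | 10 min |

Thursday's run (percent of the Z charged)

| time / min | J / % | Z / % |
|---|---|---|
| 0.833 | 3 | 98 |
| 1.33 | 6 | 97 |
| 2.50 | 3 | 94 |
| 3.00 | 4 | 94 |
| 4.00 | 4 | 91 |
| 5.00 | 3 | 91 |

Saturday's run (percent of the Z charged)

| time / s | J / % | Z / % |
|---|---|---|
| 10.0 | 5 | 90 |
| 20.0 | 9 | 88 |
| 30.0 | 14 | 84 |
| 50.0 | 16 | 79 |
| 80.0 | 15 | 73 |

Friday's run (percent of the Z charged)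

| time / min | J / % | Z / % |
|---|---|---|
| 0.417 | 12 | 88 |
| 1.33 | 11 | 88 |
| 2.50 | 12 | 84 |
| 4.00 | 14 | 86 |
| 5.00 | 10 | 87 |

(standard deviation of a reading: 1.5 percentage points)

- the best flask by amount of J, in percent of the Z charged; "all alike" if 1.5 percentage points covers them all (green / amber / red / blue / all alike)
- amount of J at the end, in percent of the Z charged, green
- amount of J at the end, in percent of the Z charged, amber
- amount of J at the end, in percent of the Z charged, red
- amount of J at the end, in percent of the Z charged, blue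



Thursday's J averaged 3.83% on 0.47 equiv of X. That gave 0.0816. I call this the catch, the J made per equivalent of X charged. Saturday's last two readings averaged 15.5% on 0.71 equiv, a catch of 0.218 at 81 °C. Both runs had cZ 0.044 M, as the four flasks have. Friday's run, at twice that cZ, I set aside.

From 56 °C to 81 °C the catch grew by a factor of 2.68. I assumed that it kept the same factor per degree, and that J follows the charge. My reckoning gave green 5.02%, red 9.07%, blue 16.4% and amber 29.6%, so amber came out highest.

The forecast differed. It chose blue, with green 3.7%, amber 11%, red 7.7% and blue 12%: “Heat raises K but destroys Z, so J peaks near 75 °C”.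

The flasks gave green 6.85%, amber 19.7%, red 10.3% and blue 14.5%, so amber was best.

    Z + X ⇌ J + L (K = 0.950, k = 0.270 M⁻¹ s⁻¹, Ea = 58.0 kJ mol⁻¹, ΔH = −19.0 kJ mol⁻¹)
    X ⇌ E (K = 18.0, k = 0.200 s⁻¹, Ea = 83.0 kJ mol⁻¹, ΔH = −90.0 kJ mol⁻¹)
    J ⇌ G (K = 2.00, k = 0.00230 s⁻¹, Ea = 92.0 kJ mol⁻¹, ΔH = −22.0 kJ mol⁻¹)
    (constants at 60 °C)

Amber's catch was 0.208, less than the 0.311 I had reckoned. At green's start, X went to E 11 times as fast as to J, forward steps alone. The neighbour flask is green with 3.80 equiv of X. My catch for 45 °C, times that charge, gave 20.1%. The flask gave 18.6%, with free X at 1.1% of its charge and cE at 0.155 M. Green's own catch was 0.0721; the neighbour's was 0.0489, with Z at 76%.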